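The route rests on cutting the aryl ether bond O1(L)–C8a(L) of the lower unit (L: rings D, F, E). Its chain O1–C2–C3(O)–C4(O) with catechol ring E is droxidopa. The benzylic carbinol is C2(L) as it stands, the amino carbon becomes C3(L) after one net inversion, and the carboxyl carbon becomes C4(L). The key step exploits the fact that C8a lies ortho to the C4 carbonyl on ring D. A fluoride there is displaced by the C2 alkoxide, which closes ring F in one operation and never breaks C2–O. The precursor is an ortho-fluoroaryl ketone bearing the benzylated upper 4-arylflavan (U) at C6(L), a 3-O-benzyl group and a free 2-OH.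

Key step: step 17

Remarks:
- Flavan numbering is used for both units (U: rings A, C, B; L: rings D, F, E). Bn = benzyl, TBS = tert-butyldimethylsilyl.
- Compounds 12, 14 and 18 are assumed to be purchased.
- For one and the same geometry, C4(U) is S in the benzylated compounds and R in 28. Ring A outranks ring D in the CIP sense only once O7(L) carries hydrogen.

Step 1
Reactants: 1 droxidopa
Product: 2 N-Boc-droxidopa
Conditions: Boc2O, NaHCO3, H2O/THF, argon, 0 °C to rt; then 1 M HCl to pH 3
Reagents that add atoms: di-tert-butyl dicarbonate, CC(C)(C)OC(=O)OC(=O)OC(C)(C)C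
Why: N-acylation of the amine with a dicarbonate (carbamate protection) is chemoselective at bicarbonate pH, where the catechol stays protonated and argon keeps it from oxidising, and it touches neither stereocentre.

Step 2
Reactants: 2 N-Boc-droxidopa
Product: 4 N-Boc-3',4'-di-O-benzyldroxidopa (free acid), via tribenzyl ester 3 (not isolated)
Conditions: BnBr (3.3 equiv), K2CO3, DMF, rt; then LiOH, H2O/THF, rt; then 1 M HCl to pH 3
Reagents that add atoms: benzyl bromide, BrCc1ccccc1; lithium hydroxide, [Li+].[OH-]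
Why: Williamson alkylation under a carbonate base reaches only the two phenols and the carboxylate, since the carbinol and the carbamate N–H are too weakly acidic, and the saponification that follows in the same flask restores the free acid without epimerising the carbamate-protected alpha carbon.

Step 3
Reactants: 4 N-Boc-3',4'-di-O-benzyldroxidopa
Product: 6 (2S,3R)-2-amino-3-[3,4-bis(benzyloxy)phenyl]-3-(TBS-oxy)propanoic acid, via tris-silyl derivative 5 (not isolated)
Conditions: TBSOTf (3.5 equiv), 2,6-lutidine, CH2Cl2, 0 °C to rt; then MeOH, rt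
Reagents that add atoms: tert-butyldimethylsilyl triflate, CC(C)(C)[Si](C)(C)OS(=O)(=O)C(F)(F)F
Why: The silyl triflate silylates the benzylic carbinol and at the same time turns the tert-butyl carbamate into a labile silyl carbamate (silyl-triflate-mediated Boc cleavage), so that methanolysis of silyl ester and silyl carbamate leaves the free amino acid with O1(L) masked while nitrogen still marks C3(L), which is what later tells the two oxygens apart.

Step 4
Reactants: 6 O-TBS amino acid
Product: 7 (2S,3R)-3-[3,4-bis(benzyloxy)phenyl]-2-hydroxy-3-(TBS-oxy)propanoic acid (threo)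
Conditions: NaNO2, dilute H2SO4, H2O/1,4-dioxane, 0 °C
Reagents that add atoms: water, O
Why: Nitrous acid deamination of an alpha-amino acid: the carboxylate displaces N2 from the diazonium ion to give an alpha-lactone that water reopens at the same carbon, so two inversions leave C3(L) with retained (2S) configuration, while short exposure to cold dilute acid should spare the hindered silyl ether.

Step 5
Reactants: 7 threo alpha-hydroxy acid
Product: 8 (2S,3R)-3-[3,4-bis(benzyloxy)phenyl]-2-hydroxy-N-methoxy-N-methyl-3-(TBS-oxy)propanamide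
Conditions: MeNHOMe·HCl, EDC·HCl, HOBt, iPr2NEt, CH2Cl2, 0 °C to rt
Reagents that add atoms: N,O-dimethylhydroxylamine hydrochloride, CNOC.Cl
Why: Carbodiimide/HOBt amide coupling gives the Weinreb amide, the amine being far more nucleophilic toward the active ester than the hindered alpha-hydroxyl, and no stereocentre is involved.

Step 6
Reactants: 8 threo alpha-hydroxy Weinreb amide
Product: 10 (2R,3R)-3-[3,4-bis(benzyloxy)phenyl]-2-hydroxy-N-methoxy-N-methyl-3-(TBS-oxy)propanamide (erythro), via 4-nitrobenzoate 9 (not isolated)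
Conditions: PPh3, DIAD, 4-O2NC6H4CO2H, toluene/THF, 0 °C to rt; then MeOH, K2CO3 (cat.), 0 °C
Reagents that add atoms: 4-nitrobenzoic acid, O=C(O)c1ccc(cc1)[N+](=O)[O-]
Why: Mitsunobu inversion: the only free hydroxyl is activated as its oxyphosphonium salt and displaced by 4-nitrobenzoate in an SN2 reaction that the adjacent carbonyl group favours, which sets C3(L) as (2R), erythro to C2(L), and catalytic transesterification then frees the inverted alcohol.

Step 7
Reactants: 10 erythro alpha-hydroxy Weinreb amide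
Product: 11 (2R,3R)-2-(benzyloxy)-3-[3,4-bis(benzyloxy)phenyl]-N-methoxy-N-methyl-3-(TBS-oxy)propanamide
Conditions: BnBr, Ag2O, Bu4NI (cat.), MS 4 Å, CH2Cl2, rt, dark
Reagents that add atoms: benzyl bromide, BrCc1ccccc1
Why: Silver-oxide-promoted Williamson benzylation runs without a free alkoxide, so the neighbouring silyl group should not migrate and the alpha carbon should not epimerise.

Step 8
Reactants: 12 5-bromo-4-fluoro-2-hydroxybenzaldehyde
Product: 13 2-(benzyloxy)-5-bromo-4-fluorobenzaldehyde
Conditions: BnBr, K2CO3, DMF, rt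
Reagents that add atoms: benzyl bromide, BrCc1ccccc1
Why: Williamson ether synthesis on the acidic salicylaldehyde phenol proceeds at room temperature, where the fluoride para to the formyl group is not yet displaced.

Step 9
Reactants: 13 2-(benzyloxy)-5-bromo-4-fluorobenzaldehyde; 14 3,4-bis(benzyloxy)acetophenone
Product: 15 (E)-3-[2-(benzyloxy)-5-bromo-4-fluorophenyl]-1-[3,4-bis(benzyloxy)phenyl]prop-2-en-1-one
Conditions: LiOH·H2O (20 mol %), EtOH/THF, rt
Reagents that add atoms: none
Why: Claisen–Schmidt condensation (aldol addition, then E1cB dehydration) gives the conjugated (E)-enone under thermodynamic control, and the catalytic mild base leaves the aryl fluoride alone.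

Step 10
Reactants: 15 chalcone
Product: 16 [3,4-bis(benzyloxy)phenyl]{(2S,3R)-3-[2-(benzyloxy)-5-bromo-4-fluorophenyl]oxiran-2-yl}methanone
Conditions: poly-D-leucine, urea·H2O2, DBU, THF, rt
Reagents that add atoms: urea–hydrogen peroxide, OO.NC(N)=O
Why: Juliá–Colonna epoxidation (Weitz–Scheffer addition of hydroperoxide inside the helical polyleucine) is an established reaction of chalcones, and since the L-polymer gives (2R,3S)-epoxy ketones the D-polymer should set the trans-(2S,3R)-epoxide, that is C3(U) and the still uninverted C4(U).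

Step 11
Reactants: 16 epoxy ketone
Product: 17 (S)-[3,4-bis(benzyloxy)phenyl]{(2R,3R)-3-[2-(benzyloxy)-5-bromo-4-fluorophenyl]oxiran-2-yl}methanol (threo)
Conditions: (S)-2-methyl-CBS-oxazaborolidine (20 mol %), BH3·SMe2, THF, −20 °C; then MeOH
Reagents that add atoms: none
Why: Corey–Bakshi–Shibata reduction: with the aryl group as the large and the oxiranyl group as the small substituent the (S)-catalyst should deliver hydride to give the (S)-carbinol under reagent control, overriding the modest substrate preference for the erythro epimer, which chromatography would remove.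

Step 12
Reactants: 17 threo epoxy alcohol; 18 3-(benzyloxy)phenol
Product: 19 (2S,3R)-2-{(R)-[3-(benzyloxy)phenoxy][3,4-bis(benzyloxy)phenyl]methyl}-3-[2-(benzyloxy)-5-bromo-4-fluorophenyl]oxirane
Conditions: PPh3, DIAD, toluene, 0 °C
Reagents that add atoms: none
Why: Mitsunobu etherification of an oxiranyl aryl carbinol with a phenol, a reaction type used in flavan-3-ol synthesis, proceeds by SN2 displacement, so the carbinol carbon is inverted to (R)-C2(U), with the electron-withdrawing epoxide and the non-polar solvent holding back ionisation.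

Step 13
Reactants: 19 aryloxy epoxide
Product: 20 (2R,3S,4S)-7-(benzyloxy)-4-[2-(benzyloxy)-5-bromo-4-fluorophenyl]-2-[3,4-bis(benzyloxy)phenyl]chroman-3-ol
Conditions: (CF3)2CHOH, 0 °C to rt
Reagents that add atoms: none
Why: Intramolecular Friedel–Crafts epoxy–arene cyclisation: hydrogen-bond activation by the fluorinated alcohol opens the epoxide at the benzylic C4(U), and the ring A carbon para to the benzyloxy group attacks anti to the departing oxygen (6-endo), so C4 is inverted, C3 keeps its oxygen and the all-equatorial 2,3-trans-3,4-trans flavan-3-ol should result.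

Step 14
Reactants: 20 4-arylflavan-3-ol
Product: 21 3-O-benzyl ether of 20 (unit U with ring D as bromide)
Conditions: NaH, BnBr, Bu4NI (cat.), DMF, 0 °C to rt
Reagents that add atoms: benzyl bromide, BrCc1ccccc1
Why: Williamson benzylation of the secondary alkoxide, which has no leaving group within reach because the fluoride of ring D is not yet activated, caps O3(U) with the same group as all other oxygens.

Step 15
Reactants: 21 bromide of unit U; 11 Weinreb amide
Product: 23 ortho-fluoroaryl ketone as its 2-O-TBS ether, via arylmagnesium chloride 22 (not isolated)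
Conditions: 21, iPrMgCl·LiCl, THF, 0 °C; then 11, −20 to 10 °C; aq. NH4Cl
Reagents that add atoms: none
Why: Halogen–magnesium exchange, accelerated by the ortho fluorine and run cold enough that the ortho-fluoroarylmagnesium does not collapse to an aryne, is followed by Weinreb ketone synthesis, in which the chelated tetrahedral adduct prevents over-addition and the weakly basic reagent leaves C3(L) untouched.

Step 16
Reactants: 23 silyl-protected ketone
Product: 24 ortho-fluoroaryl (2R,3R)-2-(benzyloxy)-3-hydroxy-3-arylpropyl ketone (precursor of the key step)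
Conditions: HF·pyridine, pyridine/THF, 0 °C to rt
Reagents that add atoms: none
Why: Fluoride-induced desilylation under buffered, slightly acidic conditions releases the beta-hydroxy ketone directly before use without ever forming its alkoxide, so neither retro-aldol cleavage nor epimerisation can start ahead of the key step.

Step 17
Reactants: 24 hydroxy ketone
Product: 26 octabenzyl dimer whose lower unit is the (2R,3R)-3-(benzyloxy)flavan-4-one, via sodium alkoxide 25 (not isolated)
Conditions: NaN(SiMe3)2 (1.0 equiv), THF (high dilution), −78 °C; then DMPU, −78 to 0 °C; pH 7 buffer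
Reagents that add atoms: none
Why: The amide base removes only the hydroxyl proton at −78 °C, and the sodium alkoxide 25 adds to the fluorine-bearing C8a(L) to give a Meisenheimer anion whose charge is taken up through C4a by the C4 carbonyl, after which loss of fluoride rearomatises ring D (addition–elimination SNAr). The closest known reaction type is the intramolecular O-arylation of alkoxides on ortho-fluoroaryl ketones that is used to make chroman-4-ones. Ring F closes as a six-membered ring, 6-endo-trig with respect to the C8a=C4a–C4=O acceptor that carries the charge (6-exo-trig only if the other Kekulé form is drawn), and both modes are geometrically easy. No stereocentre is created: O1(L) is the carbinol oxygen of droxidopa and the C2–O bond is never broken, so C2(L) is retained, while C3(L), set in step 6, ends trans-diequatorial to it, the more stable arrangement, so that slight enolisation would correct itself. The selectivity needed is O-arylation ahead of retro-aldol cleavage, C3 deprotonation and base-induced opening of the product; it is secured by exactly one equivalent of a soluble base added cold, high dilution, a dipolar cosolvent that speeds the SNAr step, the 7-OBn group lying meta to fluorine, a 3-O-benzyl group that can neither migrate nor cyclise, and sodium as counter-ion, which removes fluoride as insoluble NaF and leaves a neutral mixture. Because unit U is homochiral, any leakage would show up as separable diastereomers and not as loss of enantiopurity.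

Step 18
Reactants: 26 octabenzyl flavanone dimer
Product: 27 octabenzyl dimer with the lower unit as the (2R,3S,4S)-3-(benzyloxy)flavan-4-ol (2,3-trans-3,4-cis)
Conditions: LiBH(s-Bu)3, THF, −78 °C; then H2O
Reagents that add atoms: none
Why: Diastereoselective ketone reduction under steric approach control: the bulky trialkylborohydride avoids the axial C2–H and attacks the half-chair pyranone from the equatorial direction, so the new 4-OH is axial and cis to the equatorial 3-OBn, i.e. (4S).

Step 19
Reactants: 27 octabenzyl 3,4-cis carbinol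
Product: 28 target CNP0280090.4
Conditions: H2 (1 atm), Pd(OH)2/C, THF/MeOH, rt, stopped at full debenzylation
Reagents that add atoms: none
Why: Catalytic hydrogenolysis cleaves all eight O–CH2Ph bonds, and in a neutral, acid-free medium at one atmosphere the secondary benzylic C4(L)–OH and the cyclic benzylic C2–O1 bonds react much more slowly, as in the debenzylation of hydroxybenzylic alcohols and of oligomeric flavan-3-ols.

Compound list
1 | droxidopa, (2S,3R)-2-amino-3-(3,4-dihydroxyphenyl)-3-hydroxypropanoic acid | N[C@@H]([C@H](O)c1ccc(O)c(O)c1)C(=O)O | starting material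
2 | N-Boc-droxidopa, (2S,3R) | CC(C)(C)OC(=O)N[C@@H]([C@H](O)c1ccc(O)c(O)c1)C(=O)O | intermediate
3 | benzyl (2S,3R)-3-[3,4-bis(benzyloxy)phenyl]-2-(Boc-amino)-3-hydroxypropanoate | CC(C)(C)OC(=O)N[C@@H]([C@H](O)c1ccc(OCc2ccccc2)c(OCc2ccccc2)c1)C(=O)OCc1ccccc1 | intermediate
4 | (2S,3R)-3-[3,4-bis(benzyloxy)phenyl]-2-(Boc-amino)-3-hydroxypropanoic acid | CC(C)(C)OC(=O)N[C@@H]([C@H](O)c1ccc(OCc2ccccc2)c(OCc2ccccc2)c1)C(=O)O | intermediate
5 | tris-TBS derivative of 4 (silyl ether, silyl ester, silyl carbamate), (2S,3R) | CC(C)(C)[Si](C)(C)OC(=O)N[C@@H]([C@H](O[Si](C)(C)C(C)(C)C)c1ccc(OCc2ccccc2)c(OCc2ccccc2)c1)C(=O)O[Si](C)(C)C(C)(C)C | intermediate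
6 | (2S,3R)-2-amino-3-[3,4-bis(benzyloxy)phenyl]-3-(TBS-oxy)propanoic acid | N[C@@H]([C@H](O[Si](C)(C)C(C)(C)C)c1ccc(OCc2ccccc2)c(OCc2ccccc2)c1)C(=O)O | intermediate
7 | (2S,3R)-3-[3,4-bis(benzyloxy)phenyl]-2-hydroxy-3-(TBS-oxy)propanoic acid (threo) | O[C@@H]([C@H](O[Si](C)(C)C(C)(C)C)c1ccc(OCc2ccccc2)c(OCc2ccccc2)c1)C(=O)O | intermediate
8 | (2S,3R)-3-[3,4-bis(benzyloxy)phenyl]-2-hydroxy-N-methoxy-N-methyl-3-(TBS-oxy)propanamide | O[C@@H]([C@H](O[Si](C)(C)C(C)(C)C)c1ccc(OCc2ccccc2)c(OCc2ccccc2)c1)C(=O)N(C)OC | intermediate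
9 | (2R,3R)-2-O-(4-nitrobenzoyl) derivative, inverted at the alpha carbon | O=C(O[C@H]([C@H](O[Si](C)(C)C(C)(C)C)c1ccc(OCc2ccccc2)c(OCc2ccccc2)c1)C(=O)N(C)OC)c1ccc(cc1)[N+](=O)[O-] | intermediate
10 | (2R,3R)-3-[3,4-bis(benzyloxy)phenyl]-2-hydroxy-N-methoxy-N-methyl-3-(TBS-oxy)propanamide (erythro) | O[C@H]([C@H](O[Si](C)(C)C(C)(C)C)c1ccc(OCc2ccccc2)c(OCc2ccccc2)c1)C(=O)N(C)OC | intermediate
11 | (2R,3R)-2-(benzyloxy)-3-[3,4-bis(benzyloxy)phenyl]-N-methoxy-N-methyl-3-(TBS-oxy)propanamide | c1ccccc1CO[C@H]([C@H](O[Si](C)(C)C(C)(C)C)c1ccc(OCc2ccccc2)c(OCc2ccccc2)c1)C(=O)N(C)OC | intermediate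
12 | 5-bromo-4-fluoro-2-hydroxybenzaldehyde | O=Cc1cc(Br)c(F)cc1O | starting material
13 | 2-(benzyloxy)-5-bromo-4-fluorobenzaldehyde | O=Cc1cc(Br)c(F)cc1OCc1ccccc1 | intermediate
14 | 3,4-bis(benzyloxy)acetophenone | CC(=O)c1ccc(OCc2ccccc2)c(OCc2ccccc2)c1 | starting material
15 | (E)-3-[2-(benzyloxy)-5-bromo-4-fluorophenyl]-1-[3,4-bis(benzyloxy)phenyl]prop-2-en-1-one | O=C(/C=C/c1cc(Br)c(F)cc1OCc1ccccc1)c1ccc(OCc2ccccc2)c(OCc2ccccc2)c1 | intermediate
16 | [3,4-bis(benzyloxy)phenyl]{(2S,3R)-3-[2-(benzyloxy)-5-bromo-4-fluorophenyl]oxiran-2-yl}methanone | O=C(c1ccc(OCc2ccccc2)c(OCc2ccccc2)c1)[C@H]1O[C@@H]1c1cc(Br)c(F)cc1OCc1ccccc1 | intermediate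
17 | (S)-[3,4-bis(benzyloxy)phenyl]{(2R,3R)-3-[2-(benzyloxy)-5-bromo-4-fluorophenyl]oxiran-2-yl}methanol | O[C@@H](c1ccc(OCc2ccccc2)c(OCc2ccccc2)c1)[C@H]1O[C@@H]1c1cc(Br)c(F)cc1OCc1ccccc1 | intermediate
18 | 3-(benzyloxy)phenol | Oc1cccc(OCc2ccccc2)c1 | starting material
19 | (2S,3R)-2-{(R)-[3-(benzyloxy)phenoxy][3,4-bis(benzyloxy)phenyl]methyl}-3-[2-(benzyloxy)-5-bromo-4-fluorophenyl]oxirane | c1ccccc1COc1cccc(c1)O[C@H](c1ccc(OCc2ccccc2)c(OCc2ccccc2)c1)[C@H]1O[C@@H]1c1cc(Br)c(F)cc1OCc1ccccc1 | intermediate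
20 | (2R,3S,4S)-7-(benzyloxy)-4-[2-(benzyloxy)-5-bromo-4-fluorophenyl]-2-[3,4-bis(benzyloxy)phenyl]chroman-3-ol (2,3-trans-3,4-trans) | c1ccccc1COc1ccc2c(c1)O[C@H](c1ccc(OCc3ccccc3)c(OCc3ccccc3)c1)[C@@H](O)[C@@H]2c1cc(Br)c(F)cc1OCc1ccccc1 | intermediate
21 | (2R,3S,4S)-3,7-bis(benzyloxy)-4-[2-(benzyloxy)-5-bromo-4-fluorophenyl]-2-[3,4-bis(benzyloxy)phenyl]chroman | c1ccccc1COc1ccc2c(c1)O[C@H](c1ccc(OCc3ccccc3)c(OCc3ccccc3)c1)[C@@H](OCc1ccccc1)[C@@H]2c1cc(Br)c(F)cc1OCc1ccccc1 | intermediate
22 | arylmagnesium chloride of 21 (MgCl in place of Br at C4a(L)) | c1ccccc1COc1ccc2c(c1)O[C@H](c1ccc(OCc3ccccc3)c(OCc3ccccc3)c1)[C@@H](OCc1ccccc1)[C@@H]2c1cc([Mg]Cl)c(F)cc1OCc1ccccc1 | intermediate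
23 | (2R,3R)-2-(benzyloxy)-3-[3,4-bis(benzyloxy)phenyl]-3-(TBS-oxy)-1-{4-(benzyloxy)-2-fluoro-5-[(2R,3S,4S)-3,7-bis(benzyloxy)-2-[3,4-bis(benzyloxy)phenyl]chroman-4-yl]phenyl}propan-1-one | c1ccccc1COc1ccc2c(c1)O[C@H](c1ccc(OCc3ccccc3)c(OCc3ccccc3)c1)[C@@H](OCc1ccccc1)[C@@H]2c1cc(C(=O)[C@H](OCc3ccccc3)[C@H](O[Si](C)(C)C(C)(C)C)c3ccc(OCc4ccccc4)c(OCc4ccccc4)c3)c(F)cc1OCc1ccccc1 | intermediate
24 | 3-hydroxy ketone from 23 (free C2(L)–OH), (2R,3R) in the chain | c1ccccc1COc1ccc2c(c1)O[C@H](c1ccc(OCc3ccccc3)c(OCc3ccccc3)c1)[C@@H](OCc1ccccc1)[C@@H]2c1cc(C(=O)[C@H](OCc3ccccc3)[C@H](O)c3ccc(OCc4ccccc4)c(OCc4ccccc4)c3)c(F)cc1OCc1ccccc1 | intermediate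
25 | sodium alkoxide of 24 | c1ccccc1COc1ccc2c(c1)O[C@H](c1ccc(OCc3ccccc3)c(OCc3ccccc3)c1)[C@@H](OCc1ccccc1)[C@@H]2c1cc(C(=O)[C@H](OCc3ccccc3)[C@H]([O-])c3ccc(OCc4ccccc4)c(OCc4ccccc4)c3)c(F)cc1OCc1ccccc1.[Na+] | intermediate
26 | octa-O-benzyl dimer, upper unit (2R,3S,4S), lower unit (2R,3R)-2,3-trans-3-(benzyloxy)flavan-4-one linked through C6 | c1ccccc1COc1ccc2c(c1)O[C@H](c1ccc(OCc3ccccc3)c(OCc3ccccc3)c1)[C@@H](OCc1ccccc1)[C@@H]2c1cc2c(cc1OCc1ccccc1)O[C@H](c1ccc(OCc3ccccc3)c(OCc3ccccc3)c1)[C@@H](OCc1ccccc1)C2=O | intermediate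
27 | octa-O-benzyl dimer, lower unit (2R,3S,4S)-flavan-4-ol (2,3-trans-3,4-cis) | c1ccccc1COc1ccc2c(c1)O[C@H](c1ccc(OCc3ccccc3)c(OCc3ccccc3)c1)[C@@H](OCc1ccccc1)[C@@H]2c1cc2c(cc1OCc1ccccc1)O[C@H](c1ccc(OCc3ccccc3)c(OCc3ccccc3)c1)[C@@H](OCc1ccccc1)[C@H]2O | intermediate
28 | CNP0280090.4, upper (2R,3S,4R)-4-arylflavan-3,7,3',4'-tetrol joined from C4 to C6 of the lower (2R,3S,4S)-flavan-3,4,7,3',4'-pentol | Oc1ccc2c(c1)O[C@H](c1ccc(O)c(O)c1)[C@@H](O)[C@@H]2c1cc2c(cc1O)O[C@H](c1ccc(O)c(O)c1)[C@@H](O)[C@H]2O | target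

Total step count: 19. Seven steps lead to 11, seven lead to 21, and five follow their union.
Longest linear sequence: 12 steps, either 1 to 28 through steps 1–7 and 15–19, or 12 to 28 through steps 8–19.

Steps most likely to fail

1. Step 17.
- **Risk:** Ring D is activated by a single carbonyl group. Attack of the alkoxide on C8a may therefore be slower than fragmentation of the aldolate or proton transfer from C3. That would cleave the chain or scramble C2(L) and C3(L).
- **Fallback:** It sets out from 24 and comes back at 27, so step 18 is skipped. Compound 24 is reduced under Narasaka–Prasad conditions (Et2BOMe, NaBH4, THF/MeOH, −78 °C). Hydride is delivered to the boron chelate, in which ring E and the 3-OBn group are equatorial. This gives the 2,4-syn diol with fluoride still on ring D F1, which already has C4(L) as in 27.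
- **Closure:** Without a carbonyl group neither retro-aldol cleavage nor enolisation is possible. KH in THF/DMPU (rt to 60 °C) then lets the C2 alkoxide displace the now unactivated fluoride. This oxy-cyclisation on alkoxy-fluoroarenes is known from flavan-3-ol synthesis. The C4 alkoxide cannot reach C8a.

2. Step 4.
- **Risk:** The electron-rich aryl group or the hydrogen on C2(L) may migrate to the diazonium carbon (semipinacol pathway) faster than the carboxylate closes the alpha-lactone. The acid may also strip the silyl ether or nitrosate ring E.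
- **Fallback:** It sets out from 4 and comes back at 8. It replaces substitution at the diazonium ion by oxidation and reduction. Compound 4 is coupled with MeNHOMe·HCl (EDC·HCl, HOBt, iPr2NEt) to the N-Boc Weinreb amide F2. TBSOTf/2,6-lutidine followed by MeOH gives the O-silylated amino amide F3.
- **Deamination and reduction:** Condensation with 3,5-di-tert-butyl-1,2-benzoquinone, prototropic shift of the imine and hydrolysis at pH 3 (quinone-mediated transamination) give the alpha-keto amide F4. LiBH(s-Bu)3 at −78 °C attacks anti to the silyloxy group (polar Felkin–Anh control) and should give the threo alcohol 8.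

3. Step 19.
- **Risk:** Once O7(L) is free, the C4(L) hydroxyl is a para-hydroxybenzylic alcohol and may be lost by hydrogenolysis. The two secondary benzyl ethers cleave slowly, which prolongs the exposure. Traces of acid on the catalyst support may also start self-condensation.
- **Fallback:** It sets out from 26 and comes back at 28. The benzyl groups are removed at the ketone stage (H2, Pd(OH)2/C, THF/MeOH), where C4(L) has no hydroxyl to lose, giving the free flavanonol dimer F5.
- **Silyl sequence:** TBSOTf/2,6-lutidine gives the octakis-TBS ether F6. LiBH(s-Bu)3 at −78 °C gives the 3,4-cis carbinol F7. Bu4NF buffered with AcOH in THF then removes all silyl groups without any reducing step.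

Further compounds
F1 | step 17 | 2,4-syn diol from 24 (C4(L)–OH configured as in 27, fluoride still on ring D) | c1ccccc1COc1ccc2c(c1)O[C@H](c1ccc(OCc3ccccc3)c(OCc3ccccc3)c1)[C@@H](OCc1ccccc1)[C@@H]2c1cc([C@H](O)[C@H](OCc3ccccc3)[C@H](O)c3ccc(OCc4ccccc4)c(OCc4ccccc4)c3)c(F)cc1OCc1ccccc1
F2 | step 4 | (2S,3R)-3-[3,4-bis(benzyloxy)phenyl]-2-(Boc-amino)-3-hydroxy-N-methoxy-N-methylpropanamide | CC(C)(C)OC(=O)N[C@@H]([C@H](O)c1ccc(OCc2ccccc2)c(OCc2ccccc2)c1)C(=O)N(C)OC
F3 | step 4 | (2S,3R)-2-amino-3-[3,4-bis(benzyloxy)phenyl]-N-methoxy-N-methyl-3-(TBS-oxy)propanamide | N[C@@H]([C@H](O[Si](C)(C)C(C)(C)C)c1ccc(OCc2ccccc2)c(OCc2ccccc2)c1)C(=O)N(C)OC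
F4 | step 4 | 3-[3,4-bis(benzyloxy)phenyl]-N-methoxy-N-methyl-2-oxo-3-(TBS-oxy)propanamide, carbinol carbon configured as in 6 | O=C([C@H](O[Si](C)(C)C(C)(C)C)c1ccc(OCc2ccccc2)c(OCc2ccccc2)c1)C(=O)N(C)OC
F5 | step 19 | free phenolic dimer with the lower unit as (2R,3R)-3-hydroxyflavan-4-one | Oc1ccc2c(c1)O[C@H](c1ccc(O)c(O)c1)[C@@H](O)[C@@H]2c1cc2c(cc1O)O[C@H](c1ccc(O)c(O)c1)[C@@H](O)C2=O
F6 | step 19 | octakis-O-TBS ether of F5 | CC(C)(C)[Si](C)(C)Oc1ccc2c(c1)O[C@H](c1ccc(O[Si](C)(C)C(C)(C)C)c(O[Si](C)(C)C(C)(C)C)c1)[C@@H](O[Si](C)(C)C(C)(C)C)[C@@H]2c1cc2c(cc1O[Si](C)(C)C(C)(C)C)O[C@H](c1ccc(O[Si](C)(C)C(C)(C)C)c(O[Si](C)(C)C(C)(C)C)c1)[C@@H](O[Si](C)(C)C(C)(C)C)C2=O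
F7 | step 19 | octakis-O-TBS 3,4-cis carbinol (free C4(L)–OH) | CC(C)(C)[Si](C)(C)Oc1ccc2c(c1)O[C@H](c1ccc(O[Si](C)(C)C(C)(C)C)c(O[Si](C)(C)C(C)(C)C)c1)[C@@H](O[Si](C)(C)C(C)(C)C)[C@@H]2c1cc2c(cc1O[Si](C)(C)C(C)(C)C)O[C@H](c1ccc(O[Si](C)(C)C(C)(C)C)c(O[Si](C)(C)C(C)(C)C)c1)[C@@H](O[Si](C)(C)C(C)(C)C)[C@H]2O
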